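**Plan**

- Ring numbering (one oxolane): O1, C2 (ArCH, anti to the CH2OH on C3), C3, C4, C5 (ArCH, syn to the CH2OH on C4). The target is the (2S,3R,4R,5R) isomer: 2,5-cis, 2,3-trans, 3,4-trans, 4,5-cis.
- Enabling feature: C2 carries H and a guaiacyl group and is bonded only to O1 and C3, so it is a disguised vanillin carbonyl carbon. The CH2OH on C3 is a vinyl group after cleavage and reduction, which is the residue left by an allylsilane whose γ-carbon is C3.
- Cuts, in retrosynthetic order: the three O-benzyl bonds; the C3 arm back to CH=CH2; O1–C2 and C2–C3 together (ring opened, one aldehyde released); the C3=C alkene (Wittig); C4–C5 (aldol).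
- Forward: the aldol joins C4 to C5, the acyl carbon becomes C3 and is olefinated to the allylsilane, and the only ring then closes by insertion of C2 between O1 and C3.
- Stereochemistry: C4 and C5 come from an (R)-4-benzyloxazolidinone-controlled boron syn-aldol. C2 is relayed from C5 and C3 from C4 in the ring closure. C3 is also the thermodynamic epimer at the aldehyde stage.

Key step: step 8

Remark on the chemistry: the alkene geometry of the allylsilane is erased in the ring closure. The Z isomer is used because one olefination delivers it and because its allylic strain fixes the C3/C4 relation. The C5 oxygen enters the ring closure as its triethylsilyl ether, so that neither water nor TfOH is formed. O-Benzylvanillin and 3-(benzyloxy)propanoic acid are taken as catalogue compounds.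

**Step 1**
Reactants: 1 3-(benzyloxy)propanoic acid; 2 (4R)-4-benzyl-1,3-oxazolidin-2-one
Product: 4 (4R)-4-benzyl-3-[3-(benzyloxy)propanoyl]-1,3-oxazolidin-2-one, via mixed pivalic anhydride 3 (not isolated)
Conditions: t-BuCOCl, Et3N, THF, −20 °C; then LiCl, 2, −20 °C → rt
Reagents that add atoms: pivaloyl chloride, CC(C)(C)C(=O)Cl (its acyl group sits only in 3 and leaves again; 4 is built from 1 and 2 alone)
Why: N-acylation of an Evans oxazolidinone through the mixed pivalic anhydride with LiCl/Et3N needs no strong base, so the β-benzyloxy acyl chain is not exposed to elimination and the auxiliary stereocentre is untouched.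

**Step 2**
Reactants: 4 (4R)-4-benzyl-3-[3-(benzyloxy)propanoyl]-1,3-oxazolidin-2-one; 5 4-(benzyloxy)-3-methoxybenzaldehyde (O-benzylvanillin)
Product: 8 (4R)-4-benzyl-3-{(2R,3R)-3-[4-(benzyloxy)-3-methoxyphenyl]-2-[(benzyloxy)methyl]-3-hydroxypropanoyl}-1,3-oxazolidin-2-one, via Z-boron enolate 6 (not isolated), via boron aldolate 7 (not isolated)
Conditions: n-Bu2BOTf, Et3N, CH2Cl2, −78 → 0 °C; 5, −78 → 0 °C; then MeOH, aq. NaH2PO4/Na2HPO4 (pH 7), 30% H2O2, 0 °C
Reagents that add atoms: di-n-butylboron triflate, CCCCB(CCCC)OS(=O)(=O)C(F)(F)F (boron and butyl groups are held only in 6 and 7; 8 is built from 4 and 5 alone)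
Why: Evans boron syn-aldol reaction: soft enolisation gives the Z-enolate 6, which adds to 5 through a Zimmerman–Traxler chair on the enolate face remote from the auxiliary benzyl group and so sets C4 and C5 as the (2R,3R) syn pair (the later 4,5-cis relation), while the covalent boron enolate kept at or below 0 °C has little tendency to expel benzyl oxide.

**Step 3**
Reactants: 8 syn-aldol imide
Product: 9 (2R,3R)-3-[4-(benzyloxy)-3-methoxyphenyl]-2-[(benzyloxy)methyl]-3-hydroxy-N-methoxy-N-methylpropanamide
Conditions: MeNH(OMe)·HCl, AlMe3, CH2Cl2, −15 → 0 °C; aq. potassium sodium tartrate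
Reagents that add atoms: N,O-dimethylhydroxylamine hydrochloride, CNOC.Cl
Why: Weinreb transamidation of a β-hydroxy imide, in which the aluminium alkoxide formed at the C5 hydroxyl directs the amide to the exocyclic carbonyl, frees the auxiliary for reuse and leaves C4 and C5 unchanged.

**Step 4**
Reactants: 9 β-hydroxy Weinreb amide
Product: 10 (2R,3R)-3-[4-(benzyloxy)-3-methoxyphenyl]-2-[(benzyloxy)methyl]-N-methoxy-N-methyl-3-[(triethylsilyl)oxy]propanamide
Conditions: Et3SiCl, imidazole, DMF, 0 °C → rt
Reagents that add atoms: chlorotriethylsilane, CC[Si](Cl)(CC)CC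
Why: Routine silylation of the secondary alcohol; the triethylsilyl group shuts off retro-aldol cleavage in steps 5 and 7 and is later the group that O1 gives up in the ring closure.

**Step 5**
Reactants: 10 silylated Weinreb amide
Product: 12 (2R,3R)-3-[4-(benzyloxy)-3-methoxyphenyl]-2-[(benzyloxy)methyl]-3-[(triethylsilyl)oxy]propanal, via aluminium hemiaminal 11 (not isolated)
Conditions: i-Bu2AlH, THF, −78 °C; aq. potassium sodium tartrate
Reagents that add atoms: diisobutylaluminium hydride, CC(C)C[AlH]CC(C)C (aluminium is held only in 11; 12 gains hydrogen alone)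
Why: Reduction of a Weinreb amide stops at the chelated hemiaminal 11, which collapses to the aldehyde only on work-up, so that neither over-reduction nor epimerisation at C4 is expected.

**Step 6**
Reactants: 13 methyltriphenylphosphonium bromide; 14 (iodomethyl)trimethylsilane
Product: 16 triphenyl[2-(trimethylsilyl)ethyl]phosphonium iodide, via methylidenetriphenylphosphorane 15 (not isolated)
Conditions: n-BuLi, Et2O/THF, 0 °C; then 14, 0 °C → rt, filtration of the salt
Reagents that add atoms: none
Why: SN2 alkylation of the unstabilised ylide 15 by the primary α-silyl iodide is the established entry to this salt, which precipitates and thereby escapes deprotonation by unreacted ylide.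

**Step 7**
Reactants: 12 α-branched aldehyde; 16 triphenyl[2-(trimethylsilyl)ethyl]phosphonium iodide
Product: 18 triethyl{[(1R,2R,3Z)-1-[4-(benzyloxy)-3-methoxyphenyl]-2-[(benzyloxy)methyl]-5-(trimethylsilyl)pent-3-en-1-yl]oxy}silane, via silylethylidene ylide 17 (not isolated)
Conditions: 16, NaN(SiMe3)2, THF, 0 °C; then 12, −78 °C → rt
Reagents that add atoms: none
Why: Wittig olefination with a non-stabilised ylide under lithium-free conditions is kinetically Z-selective, converts the formyl carbon into C3 of the allylsilane in one operation, and is fast enough at −78 °C to leave the α-stereocentre C4 intact.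

**Step 8**
Reactants: 18 (Z)-silyloxy-allylsilane; 5 4-(benzyloxy)-3-methoxybenzaldehyde
Product: 20 (2S,3S,4R,5R)-2,5-bis[4-(benzyloxy)-3-methoxyphenyl]-4-[(benzyloxy)methyl]-3-ethenyloxolane, via E-oxocarbenium ion 19 (not isolated)
Conditions: Me3SiOTf (0.2 equiv), 2,6-di-tert-butyl-4-methylpyridine (0.1 equiv), 4 Å molecular sieves, CH2Cl2, −78 °C; Et3N quench at −78 °C
Reagents that add atoms: none
Why: Me3SiOTf activates 5, the silyl ether oxygen of 18 adds, and loss of the mixed disiloxane gives the E-oxocarbenium ion 19 (O1–C2); the γ-carbon of the allylsilane (C3) then attacks C2 anti to the C–Si bond and the β-silyl cation hands Me3Si+ back to triflate, which makes C2–C3, unveils the vinyl group and turns the catalyst over. The closest known reaction type is the intramolecular silyl-modified Hosomi–Sakurai reaction, by which hydroxy- and silyloxy-allylsilanes and cyclic allylsiloxanes condense with aldehydes to 3-vinyloxolanes. The oxolane closes 5-exo-trig with respect to the C3=C bond and 5-endo-trig with respect to C2=O1+, a mode that cationic C=O+ acceptors accept readily. C2 is controlled by C5: in the envelope with C3 and C4 out of the C5–O1–C2 plane the E geometry of 19 and the pseudo-equatorial C5 aryl group place both aryl groups on one face (2,5-cis), the flipped envelope being penalised by a pseudo-axial aryl group and by a cis contact at C2/C3 or C3/C4. C3 is controlled by C4: A(1,3) strain in the Z-alkene keeps H4 in the alkene plane, so C2 arrives on the alkene face that carries C5 and the vinyl group emerges trans to the C4 arm and, through the antiperiplanar array of the two π systems, trans to the C2 aryl group. The step needs attack by C3 and not by the distal alkene carbon (the Prins and 2-oxonia-Cope channel), which the β-silicon effect secures, and it needs the ionisable C5–O bond to survive, which the silyl ether (no water, no TfOH), the hindered pyridine, the catalytic acid and the quench at −78 °C secure, while the benzyl ether on the C4 arm cannot condense with 5, so that O1 alone is engaged.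

**Step 9**
Reactants: 20 3-vinyloxolane
Product: 22 (2S,3S,4R,5R)-2,5-bis[4-(benzyloxy)-3-methoxyphenyl]-4-[(benzyloxy)methyl]oxolane-3-carbaldehyde, via vicinal diol 21 (not isolated)
Conditions: OsO4 (2 mol %), NaIO4, 2,6-lutidine, 1,4-dioxane/H2O, rt; then DBU (0.1 equiv), CH2Cl2, rt
Reagents that add atoms: osmium tetroxide, O=[Os](=O)(=O)=O (delivers the oxygen atoms of 21 and 22); sodium periodate, [Na+].[O-]I(=O)(=O)=O (terminal oxidant that renews OsO4)
Why: Lemieux–Johnson cleavage touches only the monosubstituted alkene, and the short DBU treatment equilibrates C3 through the enolate toward the isomer with the formyl group trans to both neighbours (its epimer would be the all-cis oxolane), whereas β-elimination of O1 would be the reverse of a 5-endo-trig addition and is not expected with catalytic base.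

**Step 10**
Reactants: 22 oxolane-3-carbaldehyde
Product: 23 {(2S,3R,4R,5R)-2,5-bis[4-(benzyloxy)-3-methoxyphenyl]-4-[(benzyloxy)methyl]oxolan-3-yl}methanol
Conditions: NaBH4, MeOH/THF, 0 °C
Reagents that add atoms: none
Why: Borohydride reduction of the aldehyde at 0 °C is faster than enolisation, creates no stereocentre and leaves ethers and ring untouched.

**Step 11**
Reactants: 23 tribenzyl ether
Product: 24 [(2S,3R,4R,5R)-2,5-bis(4-hydroxy-3-methoxyphenyl)oxolane-3,4-diyl]dimethanol (target)
Conditions: H2 (1 atm), 10% Pd/C, EtOAc/EtOH, rt, stopped after uptake of three equivalents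
Reagents that add atoms: none
Why: Catalytic hydrogenolysis removes the two aryl benzyl ethers and the unhindered primary alkyl benzyl ether well before the two secondary, doubly flanked ring C–O bonds react in a neutral solvent, so that all four stereocentres should be kept.

**Compound list**

1 | 3-(benzyloxy)propanoic acid | O=C(O)CCOCc1ccccc1 | starting material
2 | (4R)-4-benzyl-1,3-oxazolidin-2-one | O=C1N[C@H](Cc2ccccc2)CO1 | starting material
3 | 3-(benzyloxy)propanoic pivalic anhydride | CC(C)(C)C(=O)OC(=O)CCOCc1ccccc1 | intermediate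
4 | (4R)-4-benzyl-3-[3-(benzyloxy)propanoyl]-1,3-oxazolidin-2-one | O=C(CCOCc1ccccc1)N1[C@H](Cc2ccccc2)COC1=O | intermediate
5 | 4-(benzyloxy)-3-methoxybenzaldehyde | COc1cc(C=O)ccc1OCc1ccccc1 | starting material
6 | (Z)-di-n-butylboron enolate of 4 | CCCCB(CCCC)O/C(=C\COCc1ccccc1)N1[C@H](Cc2ccccc2)COC1=O | intermediate
7 | di-n-butylboron aldolate of 8 | CCCCB(CCCC)O[C@@H](c1ccc(OCc2ccccc2)c(OC)c1)[C@@H](COCc1ccccc1)C(=O)N1[C@H](Cc2ccccc2)COC1=O | intermediate
8 | (4R)-4-benzyl-3-{(2R,3R)-3-[4-(benzyloxy)-3-methoxyphenyl]-2-[(benzyloxy)methyl]-3-hydroxypropanoyl}-1,3-oxazolidin-2-one | O[C@@H](c1ccc(OCc2ccccc2)c(OC)c1)[C@@H](COCc1ccccc1)C(=O)N1[C@H](Cc2ccccc2)COC1=O | intermediate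
9 | (2R,3R)-3-[4-(benzyloxy)-3-methoxyphenyl]-2-[(benzyloxy)methyl]-3-hydroxy-N-methoxy-N-methylpropanamide | O[C@@H](c1ccc(OCc2ccccc2)c(OC)c1)[C@@H](COCc1ccccc1)C(=O)N(C)OC | intermediate
10 | (2R,3R)-3-[4-(benzyloxy)-3-methoxyphenyl]-2-[(benzyloxy)methyl]-N-methoxy-N-methyl-3-[(triethylsilyl)oxy]propanamide | CC[Si](CC)(CC)O[C@@H](c1ccc(OCc2ccccc2)c(OC)c1)[C@@H](COCc1ccccc1)C(=O)N(C)OC | intermediate
11 | O-diisobutylaluminium hemiaminal from 10 (hemiaminal carbon undefined) | CC[Si](CC)(CC)O[C@@H](c1ccc(OCc2ccccc2)c(OC)c1)[C@@H](COCc1ccccc1)C(O[Al](CC(C)C)CC(C)C)N(C)OC | intermediate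
12 | (2R,3R)-3-[4-(benzyloxy)-3-methoxyphenyl]-2-[(benzyloxy)methyl]-3-[(triethylsilyl)oxy]propanal | CC[Si](CC)(CC)O[C@@H](c1ccc(OCc2ccccc2)c(OC)c1)[C@@H](COCc1ccccc1)C=O | intermediate
13 | methyltriphenylphosphonium bromide | C[P+](c1ccccc1)(c1ccccc1)c1ccccc1.[Br-] | starting material
14 | (iodomethyl)trimethylsilane | C[Si](C)(C)CI | starting material
15 | methylidenetriphenylphosphorane | C=P(c1ccccc1)(c1ccccc1)c1ccccc1 | intermediate
16 | triphenyl[2-(trimethylsilyl)ethyl]phosphonium iodide | C[Si](C)(C)CC[P+](c1ccccc1)(c1ccccc1)c1ccccc1.[I-] | intermediate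
17 | triphenyl[2-(trimethylsilyl)ethylidene]phosphorane | C[Si](C)(C)CC=P(c1ccccc1)(c1ccccc1)c1ccccc1 | intermediate
18 | triethyl{[(1R,2R,3Z)-1-[4-(benzyloxy)-3-methoxyphenyl]-2-[(benzyloxy)methyl]-5-(trimethylsilyl)pent-3-en-1-yl]oxy}silane | CC[Si](CC)(CC)O[C@@H](c1ccc(OCc2ccccc2)c(OC)c1)[C@@H](COCc1ccccc1)/C=C\C[Si](C)(C)C | intermediate
19 | (E)-oxocarbenium ion from 18 and 5 (cation, triflate counter-ion) | COc1cc(/C=[O+]/[C@@H](c2ccc(OCc3ccccc3)c(OC)c2)[C@@H](COCc2ccccc2)/C=C\C[Si](C)(C)C)ccc1OCc1ccccc1 | intermediate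
20 | (2S,3S,4R,5R)-2,5-bis[4-(benzyloxy)-3-methoxyphenyl]-4-[(benzyloxy)methyl]-3-ethenyloxolane | COc1cc([C@H]2O[C@@H](c3ccc(OCc4ccccc4)c(OC)c3)[C@@H](COCc3ccccc3)[C@@H]2C=C)ccc1OCc1ccccc1 | intermediate
21 | 1-{(2S,3R,4R,5R)-2,5-bis[4-(benzyloxy)-3-methoxyphenyl]-4-[(benzyloxy)methyl]oxolan-3-yl}ethane-1,2-diol (both carbinol epimers) | COc1cc([C@H]2O[C@@H](c3ccc(OCc4ccccc4)c(OC)c3)[C@@H](COCc3ccccc3)[C@@H]2C(O)CO)ccc1OCc1ccccc1 | intermediate
22 | (2S,3S,4R,5R)-2,5-bis[4-(benzyloxy)-3-methoxyphenyl]-4-[(benzyloxy)methyl]oxolane-3-carbaldehyde | COc1cc([C@H]2O[C@@H](c3ccc(OCc4ccccc4)c(OC)c3)[C@@H](COCc3ccccc3)[C@@H]2C=O)ccc1OCc1ccccc1 | intermediate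
23 | {(2S,3R,4R,5R)-2,5-bis[4-(benzyloxy)-3-methoxyphenyl]-4-[(benzyloxy)methyl]oxolan-3-yl}methanol | COc1cc([C@H]2O[C@@H](c3ccc(OCc4ccccc4)c(OC)c3)[C@@H](COCc3ccccc3)[C@@H]2CO)ccc1OCc1ccccc1 | intermediate
24 | [(2S,3R,4R,5R)-2,5-bis(4-hydroxy-3-methoxyphenyl)oxolane-3,4-diyl]dimethanol | COc1cc([C@H]2O[C@@H](c3ccc(O)c(OC)c3)[C@@H](CO)[C@@H]2CO)ccc1O | target

**Step count**

Total step count: 11. Longest linear sequence: 10 (steps 1–5 and 7–11, from 1).

**Steps most likely to fail**

**Step 8.**
- What may go wrong: ionisation of the electron-rich benzylic C5–O bond before or after ring closure, with loss of the C5 configuration.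
- What may go wrong: direct allyl transfer from the silane to the activated aldehyde in place of acetalisation.
- What may go wrong: incomplete facial selectivity at C2.

The fallback makes O1–C2 first, by acylation, and leaves only C2–C3 to the Lewis acid. It sets out from 18. The silyl ether is cleaved (Bu4NF/AcOH, THF, 0 °C) to the free (Z)-hydroxy-allylsilane F1. This is esterified with commercial 4-(benzyloxy)-3-methoxybenzoic acid (DCC, DMAP, CH2Cl2) to the aryl ester F2. Reductive acetylation (i-Bu2AlH, CH2Cl2, −78 °C; then Ac2O, pyridine, DMAP) gives the α-acetoxy ether F3. Ionisation of its acetate (Me3SiOTf, 0.1 equiv, 2,6-di-tert-butyl-4-methylpyridine, CH2Cl2, −78 °C) releases ion 19 in a unimolecular step with no free aldehyde present. The ring closure then comes back to the route at 20.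

**Step 2.**
- What may go wrong: expulsion of benzyl oxide from the β-alkoxy enolate.
- What may go wrong: erosion of the facial selectivity through coordination of the ether oxygen to boron.

The fallback avoids an enolate altogether and sets C4 and C5 by allylboration. It sets out from 5.
- Commercial benzyl prop-2-yn-1-yl ether is lithiated (n-BuLi, THF, −78 °C) and homologated with 2-(chloromethyl)-4,4,5,5-tetramethyl-1,3,2-dioxaborolane (Matteson-type 1,2-shift) to the propargylic boronate F4.
- Semihydrogenation (H2, Pd/CaCO3 poisoned with Pb(OAc)2, quinoline) gives the (Z)-allylboronate F5.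
- Addition of F5 to 5 under chiral phosphoric acid catalysis goes through a closed chair, in which the Z-boronate gives the syn product, the homoallylic alcohol F6. The catalyst is (R)-3,3'-bis(2,4,6-triisopropylphenyl)-1,1'-binaphthyl-2,2'-diyl hydrogen phosphate in toluene at −30 °C. This enantiomer is expected to give the 1R carbinol by analogy with allyl and crotyl transfer to benzaldehydes.
- Silylation (Et3SiCl, imidazole) gives the silyl ether F7.
- Lemieux–Johnson cleavage of its vinyl group (OsO4, NaIO4, 2,6-lutidine) comes back to the route at 12.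

**Step 7.**
- What may go wrong: epimerisation at C4.
- What may go wrong: β-elimination of silyloxide or benzyl oxide from the aldehyde under the basic ylide.
- What may go wrong: a drop in Z-selectivity.

The fallback replaces the ylide by non-basic chromium chemistry and a cross-coupling. It sets out from 12. Takai olefination (CrCl2, CHI3, THF, 0 °C) gives the (E)-vinyl iodide F8. Kumada coupling (Me3SiCH2MgCl, Pd(PPh3)4, THF, rt) gives the (E)-allylsilane F9. Under the conditions of step 8, F9 comes back to the route at 20, because the alkene geometry is not carried into the product. Any weaker control at C3 is levelled by the DBU treatment in step 9.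

**Further compounds**

F1 | step 8 | (1R,2R,3Z)-1-[4-(benzyloxy)-3-methoxyphenyl]-2-[(benzyloxy)methyl]-5-(trimethylsilyl)pent-3-en-1-ol | O[C@@H](c1ccc(OCc2ccccc2)c(OC)c1)[C@@H](COCc1ccccc1)/C=C\C[Si](C)(C)C
F2 | step 8 | 4-(benzyloxy)-3-methoxybenzoate of F1 | O=C(O[C@@H](c1ccc(OCc2ccccc2)c(OC)c1)[C@@H](COCc1ccccc1)/C=C\C[Si](C)(C)C)c1ccc(OCc2ccccc2)c(OC)c1
F3 | step 8 | α-acetoxy ether from F2 (both acetal epimers) | CC(=O)OC(O[C@@H](c1ccc(OCc2ccccc2)c(OC)c1)[C@@H](COCc1ccccc1)/C=C\C[Si](C)(C)C)c1ccc(OCc2ccccc2)c(OC)c1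
F4 | step 2 | 2-[4-(benzyloxy)but-2-yn-1-yl]-4,4,5,5-tetramethyl-1,3,2-dioxaborolane | CC1(C)OB(CC#CCOCc2ccccc2)OC1(C)C
F5 | step 2 | 2-[(2Z)-4-(benzyloxy)but-2-en-1-yl]-4,4,5,5-tetramethyl-1,3,2-dioxaborolane | CC1(C)OB(C/C=C\COCc2ccccc2)OC1(C)C
F6 | step 2 | (1R,2R)-1-[4-(benzyloxy)-3-methoxyphenyl]-2-[(benzyloxy)methyl]but-3-en-1-ol | O[C@@H](c1ccc(OCc2ccccc2)c(OC)c1)[C@@H](COCc1ccccc1)C=C
F7 | step 2 | triethylsilyl ether of F6 | CC[Si](CC)(CC)O[C@@H](c1ccc(OCc2ccccc2)c(OC)c1)[C@@H](COCc1ccccc1)C=C
F8 | step 7 | triethyl{[(1R,2R,3E)-1-[4-(benzyloxy)-3-methoxyphenyl]-2-[(benzyloxy)methyl]-4-iodobut-3-en-1-yl]oxy}silane | CC[Si](CC)(CC)O[C@@H](c1ccc(OCc2ccccc2)c(OC)c1)[C@@H](COCc1ccccc1)/C=C/I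
F9 | step 7 | triethyl{[(1R,2R,3E)-1-[4-(benzyloxy)-3-methoxyphenyl]-2-[(benzyloxy)methyl]-5-(trimethylsilyl)pent-3-en-1-yl]oxy}silane | CC[Si](CC)(CC)O[C@@H](c1ccc(OCc2ccccc2)c(OC)c1)[C@@H](COCc1ccccc1)/C=C/C[Si](C)(C)C
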